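C2 is 2S. Ring C is cut last in the retrosynthesis, at O1–C8a and C4–C4a, after removal of the four acid-labile O-protecting groups; the halves go back to phloroglucinol and 4-bromoresorcinol.
Enabling feature: both ring C bonds start from the adjacent ring A carbons C8a and C4a, and the C5 oxygen sits next to C4a. Ring A can therefore react as a polarised C4a–C8a aryne and O1–C2–C3–C4 as a β-oxy ester.
Half 1: phloroglucinol → dihydrocoumarin → MeMgBr opening (gives the C8 side chain and a free C8a–OH) → carbamate-directed silylation at C4a → 2-silylaryl triflate.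
Half 2: 4-bromoresorcinol → chromanone → chromene (ring B with its pyran ring) → methyl ketone → β-keto ester → hydroxy ester. Ring C closes last, when the halves are joined.
Stereochemistry: C2 is the only stereocentre. Noyori–Ikariya transfer hydrogenation of the β-keto ester sets it, and its C–O bond is never broken afterwards.

Key step: step 16

Remark: flavanone locants (O1, C2–C4, C4a, C5–C8, C8a) are used for all intermediates.

Step 1
Reactants: 1 phloroglucinol; 2 acrylic acid
Product: 3 5,7-dihydroxychroman-2-one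
Conditions: Amberlyst-15 (sulfonic acid resin), toluene, reflux, Dean–Stark trap
Reagents that add atoms: none
Why: Esterification followed by intramolecular Friedel–Crafts-type conjugate addition (hydroarylative lactonisation) over a non-dehydrating sulfonic acid is an established route from polyhydric phenols and acrylic acid to 3,4-dihydrocoumarins, and the threefold symmetry of 1 allows only one regioisomer.

Step 2
Reactants: 3 5,7-dihydroxychroman-2-one
Product: 4 5,7-bis(methoxymethoxy)chroman-2-one
Conditions: MOMCl (2.5 equiv), iPr2NEt, CH2Cl2, 0 °C → rt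
Reagents that add atoms: chloromethyl methyl ether, COCCl
Why: This is standard O-alkylation of phenols with an α-chloro ether, and the hindered amine base does not open the aryl lactone.

Step 3
Reactants: 4 5,7-bis(methoxymethoxy)chroman-2-one
Product: 5 2-(3-hydroxy-3-methylbutyl)-3,5-bis(methoxymethoxy)phenol
Conditions: MeMgBr (3.5 equiv), THF, 0 °C → rt; aq NH4Cl
Reagents that add atoms: methylmagnesium bromide, C[Mg]Br
Why: Double Grignard addition to the lactone carbonyl releases the C8a phenoxide and builds the tertiary carbinol in one operation, a routine opening of dihydrocoumarins that leaves MOM ethers untouched.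

Step 4
Reactants: 5 2-(3-hydroxy-3-methylbutyl)-3,5-bis(methoxymethoxy)phenol
Product: 6 2-(3-hydroxy-3-methylbutyl)-3,5-bis(methoxymethoxy)phenyl N-isopropylcarbamate
Conditions: iPrNCO (1.2 equiv), Et3N (0.2 equiv), CH2Cl2, rt
Reagents that add atoms: isopropyl isocyanate, CC(C)N=C=O
Why: Amine-catalysed addition of a phenol to an isocyanate (carbamoylation) is fast, whereas the tertiary alcohol is too hindered to react at room temperature, so only the C8a oxygen should be derivatised.

Step 5
Reactants: 6 2-(3-hydroxy-3-methylbutyl)-3,5-bis(methoxymethoxy)phenyl N-isopropylcarbamate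
Product: 7 3,5-bis(methoxymethoxy)-2-[3-methyl-3-(triethylsilyloxy)butyl]phenyl N-isopropylcarbamate
Conditions: TESOTf, 2,6-lutidine, CH2Cl2, −78 → 0 °C; aq NaHCO3
Reagents that add atoms: triethylsilyl trifluoromethanesulfonate, CC[Si](CC)(CC)OS(=O)(=O)C(F)(F)F
Why: A silyl triflate with a hindered pyridine base is the standard silylation of tertiary alcohols, the MOM ethers tolerate it at low temperature, and any N-silylation of the carbamate is undone on aqueous work-up.

Step 6
Reactants: 7 3,5-bis(methoxymethoxy)-2-[3-methyl-3-(triethylsilyloxy)butyl]phenyl N-isopropylcarbamate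
Product: 11 3,5-bis(methoxymethoxy)-6-[3-methyl-3-(triethylsilyloxy)butyl]-2-(trimethylsilyl)phenyl N-isopropylcarbamate, via N-silyl carbamate 8 (not isolated), via aryllithium 9 (not isolated), via bis-silyl carbamate 10 (not isolated)
Conditions: TMSOTf (1.1 equiv), TMEDA, Et2O, 0 °C → rt; n-BuLi, TMEDA, −78 °C; TMSCl, −78 °C → rt; MeOH, aq NH4Cl
Reagents that add atoms: chlorotrimethylsilane, C[Si](C)(C)Cl
Why: This is directed ortho-metalation of an O-aryl N-isopropylcarbamate after transient N-silylation, in which the carbamate (the strongest directing group on the ring) cooperates with the C5 MOM ether so that deprotonation should occur at the C–H between them (future C4a) rather than at C6, and Me3SiCl traps the anion.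

Step 7
Reactants: 11 3,5-bis(methoxymethoxy)-6-[3-methyl-3-(triethylsilyloxy)butyl]-2-(trimethylsilyl)phenyl N-isopropylcarbamate
Product: 13 3,5-bis(methoxymethoxy)-6-[3-methyl-3-(triethylsilyloxy)butyl]-2-(trimethylsilyl)phenyl trifluoromethanesulfonate, via silylphenol 12 (not isolated)
Conditions: Et2NH, DBU, MeCN, 40 °C; then PhNTf2, rt → 40 °C
Reagents that add atoms: N-phenylbis(trifluoromethanesulfonimide), O=S(=O)(N(c1ccccc1)S(=O)(=O)C(F)(F)F)C(F)(F)F
Why: Base cleaves the N–H carbamate by E1cB loss of isopropyl isocyanate, which Et2NH scavenges as a urea, and the phenoxide is sulfonylated in the same flask by the mild triflyl donor PhNTf2, the usual last stage in making 2-silylaryl triflates.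

Step 8
Reactants: 14 4-bromobenzene-1,3-diol; 15 3-methylbut-2-enoic acid
Product: 16 6-bromo-7-hydroxy-2,2-dimethylchroman-4-one
Conditions: P2O5/MeSO3H, 70 °C, short reaction time
Reagents that add atoms: none
Why: Friedel–Crafts acylation at the only unhindered activated position of 14 (para to one hydroxyl, ortho to the other, the twin site being blocked by bromine) followed by oxa-Michael closure is the standard one-pot route from resorcinols and 15 to 2,2-dimethylchroman-4-ones.

Step 9
Reactants: 16 6-bromo-7-hydroxy-2,2-dimethylchroman-4-one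
Product: 17 6-bromo-7-(methoxymethoxy)-2,2-dimethylchroman-4-one
Conditions: MOMCl, iPr2NEt, CH2Cl2, 0 °C → rt
Reagents that add atoms: chloromethyl methyl ether, COCCl
Why: Standard O-alkylation of a phenol with an α-chloro ether also removes the acidic proton that would slow the following hydride reduction.

Step 10
Reactants: 17 6-bromo-7-(methoxymethoxy)-2,2-dimethylchroman-4-one
Product: 18 racemic 6-bromo-7-(methoxymethoxy)-2,2-dimethylchroman-4-ol
Conditions: NaBH4, MeOH/THF, 0 °C → rt
Reagents that add atoms: none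
Why: This is a borohydride reduction of an aryl ketone, and the new carbinol centre forms as a racemate that is erased in step 11.

Step 11
Reactants: 18 racemic 6-bromo-7-(methoxymethoxy)-2,2-dimethylchroman-4-ol
Product: 20 6-bromo-7-(methoxymethoxy)-2,2-dimethyl-2H-chromene, via benzylic mesylate 19 (not isolated)
Conditions: MsCl, Et3N (excess), CH2Cl2, 0 °C → reflux
Reagents that add atoms: none
Why: Mesylation of the electron-rich benzylic alcohol is followed by amine-assisted elimination, a non-acidic chromanol-to-chromene dehydration that spares the MOM ether.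

Step 12
Reactants: 20 6-bromo-7-(methoxymethoxy)-2,2-dimethyl-2H-chromene
Product: 22 1-[7-(methoxymethoxy)-2,2-dimethyl-2H-chromen-6-yl]ethan-1-one, via aryllithium 21 (not isolated)
Conditions: n-BuLi, THF, −78 °C; MeC(O)N(OMe)Me, −78 → 0 °C; aq NH4Cl
Reagents that add atoms: N-methoxy-N-methylacetamide, CC(=O)N(C)OC
Why: Bromine–lithium exchange, helped by the neighbouring MOM oxygen, is followed by a Weinreb ketone synthesis whose chelated tetrahedral adduct prevents a second addition.

Step 13
Reactants: 22 1-[7-(methoxymethoxy)-2,2-dimethyl-2H-chromen-6-yl]ethan-1-one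
Product: 23 methyl 3-[7-(methoxymethoxy)-2,2-dimethyl-2H-chromen-6-yl]-3-oxopropanoate
Conditions: NaH (2.5 equiv), (MeO)2CO, THF, reflux; aq NH4Cl
Reagents that add atoms: dimethyl carbonate, COC(=O)OC
Why: This is a crossed Claisen condensation of a methyl ketone enolate with dimethyl carbonate, driven by irreversible deprotonation of the β-keto ester formed.

Step 14
Reactants: 23 methyl 3-[7-(methoxymethoxy)-2,2-dimethyl-2H-chromen-6-yl]-3-oxopropanoate
Product: 24 methyl (S)-3-hydroxy-3-[7-(methoxymethoxy)-2,2-dimethyl-2H-chromen-6-yl]propanoate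
Conditions: RuCl(p-cymene)[(S,S)-TsDPEN] (1 mol %), HCO2H/Et3N (5:2), CH2Cl2, 30 °C
Reagents that add atoms: none
Why: In this Noyori–Ikariya asymmetric transfer hydrogenation, established for aryl β-keto esters, the aryl group lies under the cymene ligand (CH/π attraction) in the six-membered transition state, so the (S,S)-catalyst should deliver hydride to the Re face and give the S carbinol (future C2), while the metal hydride leaves the chromene C=C bond alone.

Step 15
Reactants: 24 methyl (S)-3-hydroxy-3-[7-(methoxymethoxy)-2,2-dimethyl-2H-chromen-6-yl]propanoate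
Product: 25 methyl (S)-3-[7-(methoxymethoxy)-2,2-dimethyl-2H-chromen-6-yl]-3-(trimethylsilyloxy)propanoate
Conditions: TMSCl, imidazole, CH2Cl2, 0 °C; non-aqueous filtration, used directly
Reagents that add atoms: chlorotrimethylsilane, C[Si](C)(C)Cl
Why: Routine silylation of a secondary alcohol does not involve the stereocentre and turns the hydroxyl group into a proton-free alkoxide source that fluoride can release.

Step 16
Reactants: 13 3,5-bis(methoxymethoxy)-6-[3-methyl-3-(triethylsilyloxy)butyl]-2-(trimethylsilyl)phenyl trifluoromethanesulfonate; 25 methyl (S)-3-[7-(methoxymethoxy)-2,2-dimethyl-2H-chromen-6-yl]-3-(trimethylsilyloxy)propanoate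
Product: 29 (2S)-5,7-bis(methoxymethoxy)-2-[7-(methoxymethoxy)-2,2-dimethyl-2H-chromen-6-yl]-8-[3-methyl-3-(triethylsilyloxy)butyl]chroman-4-one, via aryne 26 (not isolated), via caesium alkoxide 27 (not isolated), via aryl carbanion 28 (not isolated)
Conditions: 13 (1.0 equiv), 25 (1.3 equiv), dried CsF (1.5 equiv), 18-crown-6 (0.2 equiv), THF, 25 → 45 °C; quench with pH 7 phosphate buffer, 0 °C
Reagents that add atoms: none
Why: Proposed new method: fluoride, and every alkoxide set free later, removes Me3Si from C4a of 13 so that triflate leaves C8a and aryne 26 forms, while the same silicon transfer uncovers alkoxide 27 from 25 in a medium that contains no O–H proton. The oxygen of 27 adds to C8a (O1–C8a), and the carbanion left at C4a in 28 attacks the ester carbonyl in a 6-exo-trig acyl substitution (C4a–C4) that closes ring C and expels methoxide, which unreacted 25 takes up as MeOSiMe3, so that no strong base remains to open the flavanone by retro-oxa-Michael reaction. The closest known reaction types are the CsF-mediated annulation of 2-silylaryl triflates with methyl salicylates to xanthones and the O-arylation of aliphatic alcohols by arynes; new are the aliphatic β-oxido ester as partner and an enolisable chroman-4-one as product. No stereocentre is created: neither the C2–O nor the C2–H bond of 25 is touched, so the S configuration from step 14 is retained as long as capture of 27 outruns its retro-aldol cleavage, which the slow heterogeneous supply of fluoride and the resulting low level of free alkoxide should secure. The regioselectivity needed, O-attack at C8a and not at C4a, is secured by the σ-withdrawing C5 oxygen, which distorts 26 so that C8a is the more linear and more electrophilic terminus and the charge develops at C4a next to that oxygen, the C8 chain opposing this only by its bulk. The chemoselectivity needed, acylation of the C4a carbanion ahead of its protonation, is secured by the aprotic medium and by the ester carbonyl being placed to close a six-membered ring, and the tertiary TES ether should outlast the far more accessible Me3Si groups because fluoride is not used in large excess.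

Step 17
Reactants: 29 (2S)-5,7-bis(methoxymethoxy)-2-[7-(methoxymethoxy)-2,2-dimethyl-2H-chromen-6-yl]-8-[3-methyl-3-(triethylsilyloxy)butyl]chroman-4-one
Product: 30 (2S)-5,7-dihydroxy-2-(7-hydroxy-2,2-dimethyl-2H-chromen-6-yl)-8-(3-hydroxy-3-methylbutyl)chroman-4-one (target)
Conditions: HCl (about 1 M) in MeOH, 40 °C; aq NaHCO3 to pH 6–7
Reagents that add atoms: none
Why: Acid-catalysed transacetalisation of the three aryl MOM ethers and solvolysis of the tertiary TES ether in methanol is a standard last step for MOM-protected flavanones, no base is present that could racemise C2 by retro-oxa-Michael opening, and the acid is kept dilute to spare the chromene and the tertiary alcohol.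

Compound list
1 | phloroglucinol | Oc1cc(O)cc(O)c1 | starting material
2 | acrylic acid | C=CC(=O)O | starting material
3 | 5,7-dihydroxychroman-2-one | O=C1CCc2c(O)cc(O)cc2O1 | intermediate
4 | 5,7-bis(methoxymethoxy)chroman-2-one | O=C1CCc2c(OCOC)cc(OCOC)cc2O1 | intermediate
5 | 2-(3-hydroxy-3-methylbutyl)-3,5-bis(methoxymethoxy)phenol | CC(C)(O)CCc1c(O)cc(OCOC)cc1OCOC | intermediate
6 | 2-(3-hydroxy-3-methylbutyl)-3,5-bis(methoxymethoxy)phenyl N-isopropylcarbamate | CC(C)(O)CCc1c(OC(=O)NC(C)C)cc(OCOC)cc1OCOC | intermediate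
7 | 3,5-bis(methoxymethoxy)-2-[3-methyl-3-(triethylsilyloxy)butyl]phenyl N-isopropylcarbamate | CC(C)(O[Si](CC)(CC)CC)CCc1c(OC(=O)NC(C)C)cc(OCOC)cc1OCOC | intermediate
8 | N-trimethylsilyl derivative of 7 | CC(C)(O[Si](CC)(CC)CC)CCc1c(OC(=O)N(C(C)C)[Si](C)(C)C)cc(OCOC)cc1OCOC | intermediate
9 | aryllithium from 8, lithium on the ring carbon between the carbamate-bearing carbon and the neighbouring MOM-bearing carbon (future C4a) | CC(C)(O[Si](CC)(CC)CC)CCc1c(OC(=O)N(C(C)C)[Si](C)(C)C)c([Li])c(OCOC)cc1OCOC | intermediate
10 | N-trimethylsilyl derivative of 11 | CC(C)(O[Si](CC)(CC)CC)CCc1c(OC(=O)N(C(C)C)[Si](C)(C)C)c([Si](C)(C)C)c(OCOC)cc1OCOC | intermediate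
11 | 3,5-bis(methoxymethoxy)-6-[3-methyl-3-(triethylsilyloxy)butyl]-2-(trimethylsilyl)phenyl N-isopropylcarbamate | CC(C)(O[Si](CC)(CC)CC)CCc1c(OC(=O)NC(C)C)c([Si](C)(C)C)c(OCOC)cc1OCOC | intermediate
12 | 3,5-bis(methoxymethoxy)-6-[3-methyl-3-(triethylsilyloxy)butyl]-2-(trimethylsilyl)phenol | CC(C)(O[Si](CC)(CC)CC)CCc1c(O)c([Si](C)(C)C)c(OCOC)cc1OCOC | intermediate
13 | 3,5-bis(methoxymethoxy)-6-[3-methyl-3-(triethylsilyloxy)butyl]-2-(trimethylsilyl)phenyl trifluoromethanesulfonate | CC(C)(O[Si](CC)(CC)CC)CCc1c(OCOC)cc(OCOC)c([Si](C)(C)C)c1OS(=O)(=O)C(F)(F)F | intermediate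
14 | 4-bromobenzene-1,3-diol | Oc1ccc(Br)c(O)c1 | starting material
15 | 3-methylbut-2-enoic acid | CC(C)=CC(=O)O | starting material
16 | 6-bromo-7-hydroxy-2,2-dimethylchroman-4-one | O=C1CC(C)(C)Oc2cc(O)c(Br)cc12 | intermediate
17 | 6-bromo-7-(methoxymethoxy)-2,2-dimethylchroman-4-one | O=C1CC(C)(C)Oc2cc(OCOC)c(Br)cc12 | intermediate
18 | racemic 6-bromo-7-(methoxymethoxy)-2,2-dimethylchroman-4-ol | OC1CC(C)(C)Oc2cc(OCOC)c(Br)cc12 | intermediate
19 | racemic 6-bromo-7-(methoxymethoxy)-2,2-dimethylchroman-4-yl methanesulfonate | CS(=O)(=O)OC1CC(C)(C)Oc2cc(OCOC)c(Br)cc12 | intermediate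
20 | 6-bromo-7-(methoxymethoxy)-2,2-dimethyl-2H-chromene | Brc1cc2c(cc1OCOC)OC(C)(C)C=C2 | intermediate
21 | [7-(methoxymethoxy)-2,2-dimethyl-2H-chromen-6-yl]lithium | [Li]c1cc2c(cc1OCOC)OC(C)(C)C=C2 | intermediate
22 | 1-[7-(methoxymethoxy)-2,2-dimethyl-2H-chromen-6-yl]ethan-1-one | CC(=O)c1cc2c(cc1OCOC)OC(C)(C)C=C2 | intermediate
23 | methyl 3-[7-(methoxymethoxy)-2,2-dimethyl-2H-chromen-6-yl]-3-oxopropanoate | COC(=O)CC(=O)c1cc2c(cc1OCOC)OC(C)(C)C=C2 | intermediate
24 | methyl (S)-3-hydroxy-3-[7-(methoxymethoxy)-2,2-dimethyl-2H-chromen-6-yl]propanoate | O[C@H](c1cc2c(cc1OCOC)OC(C)(C)C=C2)CC(=O)OC | intermediate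
25 | methyl (S)-3-[7-(methoxymethoxy)-2,2-dimethyl-2H-chromen-6-yl]-3-(trimethylsilyloxy)propanoate | C[Si](C)(C)O[C@H](c1cc2c(cc1OCOC)OC(C)(C)C=C2)CC(=O)OC | intermediate
26 | 3,5-bis(methoxymethoxy)-6-[3-methyl-3-(triethylsilyloxy)butyl]-1,2-didehydrobenzene (C4a–C8a aryne) | CC(C)(O[Si](CC)(CC)CC)CCC1=C(OCOC)C=C(OCOC)C#C1 | intermediate
27 | caesium (S)-alkoxide of 24 | [Cs+].[O-][C@H](c1cc2c(cc1OCOC)OC(C)(C)C=C2)CC(=O)OC | intermediate
28 | caesium salt of the (S)-O-aryl ether carbanion, charge at C4a | [Cs+].CC(C)(O[Si](CC)(CC)CC)CCc1c(OCOC)cc(OCOC)[c-]c1O[C@H](c1cc2c(cc1OCOC)OC(C)(C)C=C2)CC(=O)OC | intermediate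
29 | (2S)-5,7-bis(methoxymethoxy)-2-[7-(methoxymethoxy)-2,2-dimethyl-2H-chromen-6-yl]-8-[3-methyl-3-(triethylsilyloxy)butyl]chroman-4-one | CC(C)(O[Si](CC)(CC)CC)CCc1c(OCOC)cc(OCOC)c2c1O[C@H](c1cc3c(cc1OCOC)OC(C)(C)C=C3)CC2=O | intermediate
30 | (2S)-5,7-dihydroxy-2-(7-hydroxy-2,2-dimethyl-2H-chromen-6-yl)-8-(3-hydroxy-3-methylbutyl)chroman-4-one | CC(C)(O)CCc1c(O)cc(O)c2c1O[C@H](c1cc3c(cc1O)OC(C)(C)C=C3)CC2=O | target

Total step count: 17 (steps 1–7 for the ring A half, steps 8–15 for the ring B half, steps 16–17 after the union).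
Longest linear sequence: 10 steps (steps 8–17).

Steps most likely to fail

1. Step 16.
- Processes at risk:
  - The bulky secondary alkoxide may add too slowly to the hindered C8a terminus, or at C4a.
  - The C4a carbanion may be quenched by abstracting a C3 proton, with β-elimination following, instead of being acylated.
  - The free alkoxide may fragment by retro-aldol reaction and lose enantiopurity.
  - The alkoxide may attack the sulfur of the triflate.
  - The TES group may be lost early, so that the side-chain oxygen captures the aryne.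
- Fallback by known chemistry, from 7 and 20 back to 29. Ring C is closed at O1–C2 instead, and the configuration is obtained by resolution.
  - Aryllithium 9 is generated from 7 as in step 6. It is quenched with N-methoxy-N-methylacetamide and gives, after methanolic work-up, 2-acetyl-3,5-bis(methoxymethoxy)-6-[3-methyl-3-(triethylsilyloxy)butyl]phenyl N-isopropylcarbamate F1.
  - Et2NH and DBU in MeCN then remove the carbamate to give 1-{2-hydroxy-4,6-bis(methoxymethoxy)-3-[3-methyl-3-(triethylsilyloxy)butyl]phenyl}ethan-1-one F2.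
  - Aryllithium 21, made from 20 as in step 12, is formylated with DMF to 7-(methoxymethoxy)-2,2-dimethyl-2H-chromene-6-carbaldehyde F3.
  - Claisen–Schmidt condensation of F2 with F3 (KOH, EtOH, rt) should give the (E)-2'-hydroxychalcone F4.
  - NaOAc in refluxing EtOH closes F4 by oxa-Michael addition to the racemic flavanone F5.
  - Kinetic resolution by asymmetric transfer hydrogenation (Cp*RhCl[(R,R)-TsDPEN], HCO2H/Et3N, EtOAc, rt), a known treatment of racemic flavanones, should reduce the R enantiomer to the cis-(2R,4R)-flavan-4-ol F6. It leaves 29, which is separated by chromatography.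

2. Step 6.
- Processes at risk:
  - Deprotonation may compete at C6, between the two MOM ethers.
  - The carbamoyl group may migrate to carbon on warming (anionic ortho-Fries rearrangement).
  - The silyl triflate may attack the MOM acetals.
- Fallback, from 7 back to 13, replacing steps 6 and 7. Silicon is brought in by electrophilic bromination and O→C silyl migration instead of deprotonation.
  - Et2NH and DBU in MeCN free 3,5-bis(methoxymethoxy)-2-[3-methyl-3-(triethylsilyloxy)butyl]phenol F7.
  - Amine-mediated ortho-bromination (NBS, catalytic iPr2NH, CH2Cl2, −78 → 0 °C), steered by the free hydroxyl group, should give the 2-bromophenol F8.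
  - Hexamethyldisilazane in THF at 60 °C gives the aryl trimethylsilyl ether F9.
  - n-BuLi in THF at −78 °C triggers bromine–lithium exchange and retro-Brook rearrangement to the lithium phenolate F10.
  - F10 is trapped in the same flask with Tf2O to give 13.

3. Step 17.
- Processes at risk under Brønsted acid:
  - Methanol may add to the electron-rich chromene double bond.
  - The side-chain carbinol may ionise and close onto the C7 phenol.
  - The benzylic C2–O1 bond, activated by the oxygenated ring B, may ionise reversibly and erode the configuration.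
- Fallback, from 29 back to 30. The acetals are exchanged for silicon under buffered aprotic conditions rather than solvolysed, and the two kinds of silyl group are then removed separately.
  - TMSOTf and 2,2'-bipyridyl in MeCN (0 °C → rt) convert the three aryl MOM ethers into the tris(trimethylsilyl) ether F11, the methoxymethyl groups ending on the bipyridine nitrogen.
  - Addition of water hydrolyses the aryl silyl ethers to the TES-protected triphenol F12.
  - HF·pyridine buffered with pyridine in THF at 0 °C then frees the tertiary alcohol to give 30.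

Further compounds
F1 | step 16 | 2-acetyl-3,5-bis(methoxymethoxy)-6-[3-methyl-3-(triethylsilyloxy)butyl]phenyl N-isopropylcarbamate | CC(C)(O[Si](CC)(CC)CC)CCc1c(OC(=O)NC(C)C)c(C(C)=O)c(OCOC)cc1OCOC
F2 | step 16 | 1-{2-hydroxy-4,6-bis(methoxymethoxy)-3-[3-methyl-3-(triethylsilyloxy)butyl]phenyl}ethan-1-one | CC(C)(O[Si](CC)(CC)CC)CCc1c(O)c(C(C)=O)c(OCOC)cc1OCOC
F3 | step 16 | 7-(methoxymethoxy)-2,2-dimethyl-2H-chromene-6-carbaldehyde | O=Cc1cc2c(cc1OCOC)OC(C)(C)C=C2
F4 | step 16 | (E)-1-{2-hydroxy-4,6-bis(methoxymethoxy)-3-[3-methyl-3-(triethylsilyloxy)butyl]phenyl}-3-[7-(methoxymethoxy)-2,2-dimethyl-2H-chromen-6-yl]prop-2-en-1-one | CC(C)(O[Si](CC)(CC)CC)CCc1c(O)c(C(=O)/C=C/c2cc3c(cc2OCOC)OC(C)(C)C=C3)c(OCOC)cc1OCOC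
F5 | step 16 | racemic 5,7-bis(methoxymethoxy)-2-[7-(methoxymethoxy)-2,2-dimethyl-2H-chromen-6-yl]-8-[3-methyl-3-(triethylsilyloxy)butyl]chroman-4-one | CC(C)(O[Si](CC)(CC)CC)CCc1c(OCOC)cc(OCOC)c2c1OC(c1cc3c(cc1OCOC)OC(C)(C)C=C3)CC2=O
F6 | step 16 | (2R,4R)-5,7-bis(methoxymethoxy)-2-[7-(methoxymethoxy)-2,2-dimethyl-2H-chromen-6-yl]-8-[3-methyl-3-(triethylsilyloxy)butyl]chroman-4-ol | CC(C)(O[Si](CC)(CC)CC)CCc1c(OCOC)cc(OCOC)c2c1O[C@@H](c1cc3c(cc1OCOC)OC(C)(C)C=C3)C[C@H]2O
F7 | step 6 | 3,5-bis(methoxymethoxy)-2-[3-methyl-3-(triethylsilyloxy)butyl]phenol | CC(C)(O[Si](CC)(CC)CC)CCc1c(O)cc(OCOC)cc1OCOC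
F8 | step 6 | 2-bromo-3,5-bis(methoxymethoxy)-6-[3-methyl-3-(triethylsilyloxy)butyl]phenol | CC(C)(O[Si](CC)(CC)CC)CCc1c(O)c(Br)c(OCOC)cc1OCOC
F9 | step 6 | {2-bromo-3,5-bis(methoxymethoxy)-6-[3-methyl-3-(triethylsilyloxy)butyl]phenoxy}trimethylsilane | CC(C)(O[Si](CC)(CC)CC)CCc1c(O[Si](C)(C)C)c(Br)c(OCOC)cc1OCOC
F10 | step 6 | lithium 3,5-bis(methoxymethoxy)-6-[3-methyl-3-(triethylsilyloxy)butyl]-2-(trimethylsilyl)phenolate | [Li+].CC(C)(O[Si](CC)(CC)CC)CCc1c([O-])c([Si](C)(C)C)c(OCOC)cc1OCOC
F11 | step 17 | (2S)-2-[2,2-dimethyl-7-(trimethylsilyloxy)-2H-chromen-6-yl]-8-[3-methyl-3-(triethylsilyloxy)butyl]-5,7-bis(trimethylsilyloxy)chroman-4-one | CC(C)(O[Si](CC)(CC)CC)CCc1c(O[Si](C)(C)C)cc(O[Si](C)(C)C)c2c1O[C@H](c1cc3c(cc1O[Si](C)(C)C)OC(C)(C)C=C3)CC2=O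
F12 | step 17 | (2S)-5,7-dihydroxy-2-(7-hydroxy-2,2-dimethyl-2H-chromen-6-yl)-8-[3-methyl-3-(triethylsilyloxy)butyl]chroman-4-one | CC(C)(O[Si](CC)(CC)CC)CCc1c(O)cc(O)c2c1O[C@H](c1cc3c(cc1O)OC(C)(C)C=C3)CC2=O
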